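All runs are simulated for an exercise; the scatter is artificial.

all flasks: electrophile 13 mM

| flask | nucleophile | free base | remark | time |
|---|---|---|---|---|
| epsilon | 39 mM (fed, over 25 min) | 4.8 mM | run made earlier |  |
| beta | 39 mM (fed, over 25 min) | 5 mM | run made earlier |  |
| delta | 39 mM (fed, over 25 min) | 9.2 mM | run made earlier |  |
| Thursday's | 39.0 mM (fed, over 25 min) | 7.80 mM |  | 6.0 h |
| Monday's | 39.0 mM (fed, over 25 min) | 3.90 mM |  | 6.0 h |

| run | time / h | electrophile / % | product / % |
|---|---|---|---|
| epsilon | 0.417 | 85.2 | 15.7 |
| epsilon | 1.00 | 57.1 | 41.6 |
| epsilon | 2.00 | 34.5 | 66.3 |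
| epsilon | 3.00 | 22.0 | 77.1 |
| epsilon | 4.00 | 15.5 | 85.0 |
| beta | 0.333 | 91.1 | 9.0 |
| beta | 0.667 | 71.2 | 28.8 |
| beta | 1.33 | 48.3 | 52.0 |
| beta | 2.00 | 35.1 | 65.8 |
| beta | 4.00 | 15.2 | 84.0 |
| delta | 0.833 | 63.2 | 35.5 |
| delta | 1.50 | 44.0 | 55.8 |
| delta | 2.50 | 27.3 | 72.6 |
| delta | 3.00 | 21.3 | 78.2 |
| delta | 4.00 | 14.8 | 84.9 |

(standard deviation of a reading: 0.5 percentage points)

- in percentages every species weighs as the electrophile in it: one homo dimer counts as two
- the earlier runs were read with a standard deviation of 0.5 percentage points
- what may be going on: electrophile + nucleophile -> acid set free + product; nucleophile + acid set free <-> protonated nucleophile; acid set free + free base <-> salt of the base; 2 electrophile -> homo dimer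

- part of the electrophile that has reacted at the end, Thursday's
- part of the electrophile that has reacted at the end, Monday's
- what raising the concentration of free base from its lowest to its highest value here does to the part of the electrophile that has reacted (changes below 5 percentage points count as none) (no change / it rises / it falls)

Electrophile cannot react past the point where nucleophile is used up, and that point comes sooner if the acid set free takes a second nucleophile for each product. I assume it does and write the balance of the electrophile, charged in the smaller amount. The number is the cover R, the nucleophile charge over twice the electrophile charge: 1.50. R stands above one, so electrophile is the limiting reagent in these recipes.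

One number is not enough: R carries no clock. With a the fraction of electrophile left, free nucleophile here is (1 + 2a) electrophile charges, so after the feed Q = ln((1 + 2a)/a) grows at a steady rate κ. In the beta run Q climbs from 1.40 to 2.15, so κ reads 0.279 /h. The delta run, with 9.2 mM of free base, reads 0.287 /h, so I leave free base out. At 6.0 h, Q reaches 2.71, which leaves 7.69 % and gives me 92.3 % reacted in both Thursday's and Monday's.

The forecast differs slightly: 92.6 % for Thursday's, 91.5 % for Monday's and no change, reasoning “so base has only a weak effect”.

The flask gives 92.3 % on Thursday's and 92.2 % on Monday's, a change of 0.013 percentage points: no change.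

    electrophile + nucleophile → acid set free + product (k = 0.00590 /M/s)
    nucleophile + acid set free ⇌ protonated nucleophile, settled at all times (K = 2.40 × 10⁵ /M)
    acid set free + free base ⇌ salt of the base (K = 4100 /M, k = 0.400 /M/s)
    2 electrophile → homo dimer (k = 6.50 × 10⁻⁶ /M/s)

On Thursday's, R predicts 38.5 % of the nucleophile left, and 39 % stands there at 6.00 h. The neighbouring flask is Thursday's with 9.8 mM of nucleophile, so its R is 0.377. If acid set free went to nucleophile alone, nucleophile there would be used up at 37.7 % reacted, but that is no ceiling, since this flask also holds free base to take acid. It reaches 35.0 % at 6.00 h, with 11 % of its nucleophile unbound.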